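I counted in one unit, the fraction of the charge, so the solubility of target became 1.50% of the charge.

substrate 0.20 M; gas phase 26 mM (held); time 20 h

    target ⇌ isomer of the product (K1 = 0.54, k1 = 0.32 h⁻¹)
    dissolved gas + target → over-reacted product (k2 = 18 M⁻¹ h⁻¹)
    substrate + dissolved gas → target (k3 = 27 M⁻¹ h⁻¹)
    target → over-reaction product (k4 = 0.23 h⁻¹)
    crystals ⇌ target, rate k5*(cs5 - [target]) while solid is left; crystals form when [target] > cs5 (cs5 = 3.0 mM, k5 = 1.1 h⁻¹)
    gas phase ⇌ dissolved gas, rate k6*(csat - [dissolved gas]) (k6 = 4.0 h⁻¹, csat = 26 mM)

- delta: doubling the saturation concentration of gas phase, all else as stated
- theta: doubling the dissolution coefficient of step 5, all else as stated
- beta: doubling the transfer coefficient of step 6, all else as stated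
- gamma: doubling the solubility in step 5, all else as stated

* target and crystals together at 20 h, in percent of the substrate charged
* the change that raises the amount of target and crystals together at 20 h, in percent of the substrate charged most ("none" if none brings more than 2 percentage points) (delta / theta / beta / gamma / none)
* amount of target and crystals together at 20 h, in percent of the substrate charged, after beta

- for target the crystals are counted in
- as a solid, counted per litre of solution: crystals
- at the start none of the gas is dissolved
- run time (flask): 20 h

The bench rule for such a flask says that what has crystallised is safe, so I first asked what fraction of the target reaches the crystals. With the dissolved gas taken at its saturation value, dissolved target is lost at 0.698 h⁻¹, a pseudo-first-order loss through both destructive steps. Its excess over the solubility enters the crystals at 1.1 h⁻¹, which is faster, by a ratio of 1.58. So the capture share, crystal growth over crystal growth plus loss, came to 61.2%. Dissolved target and the isomer of the product relax towards each other with a half-life of 0.760 h, much shorter than the run, so in my reckoning the isomer carried nothing away.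

The rule stops where crystals dissolve again into a solution in which target is being destroyed. For the late part of the run I reckoned that solution to balance at the capture share of the solubility, and I called drain the fraction of the charge lost through it, reckoned over the whole run, at 13 percentage points. Drain over capture came to 0.209 for this flask, and by this reckoning the rule fails as the ratio nears one, where the drain equals what was captured. The substrate needs some hours to go, so I guessed the drain acts over half the run, and my estimate was 54.8%. In my reckoning, doubling the dissolution coefficient raised capture to 75.9% and the estimate to 68.0%, so I chose theta. The transfer coefficient enters neither quantity, so for beta my reckoning stayed at 54.8%.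

The forecast gave 58%, theta and 53%, holding that “Faster crystallisation (theta) is the only change that shortens target's exposure in solution”. The simulation gave 55.3%, with theta gaining 10 points, and 52.5% after beta, below my 54.8%.

In this flask, the limit of solubility and the time given act together on target and crystals: without that limit they stood at 0.209% at 20 h, and left ten times as long they stood at 0%. In this flask they fell from 61.0% at 10.0 h to 55.3% at 20.0 h, against my half-run drain of 6.4 points. For the flask charged with 0.050 M I reckon a ratio of 0.838 and a drain of 51 points, and that flask ended with target and crystals at 13.7%.

The constants used here come from no measurement.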